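**Strategy.** Eudesmane numbering is used (C10 = methyl-bearing ring-fusion carbon; C9 carries the ester, C7 the acrylic acid, C4 the carbinol). Everything rests on opening cyclohexane ring B at C8–C9 and C5–C10: a thermal intramolecular Diels–Alder reaction of an acyclic triene, diene C5=C6–C7=C8 onto (E)-enone C9=C10 through the C1–C4 tether, closes rings A and B at once and sets C5, C9 and C10. It exploits oxygenated C9 next to quaternary C10: the 3-methylpentanoyl group, bonded to C9 through its carbonyl carbon, activates the dienophile and later becomes the ester by Baeyer–Villiger oxidation. The linalool-derived C4 carbinol steers cyclisation and C7 hydrogenation, then is reset by dehydration–hydration.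

Key step: step 8

Remark: (S)-(+)-linalool of high enantiomeric purity, (S)-3-methylpentanoic acid and 3-bromobut-3-en-1-ol are taken as commercial; in the bicyclic compounds β denotes the face of the C10 methyl group (C14).

**Step 1**
Reactants: 1 (S)-(+)-linalool
Product: 2 (5S)-5-ethenyl-5-methyloxolan-2-ol (lactol; anomer mixture)
Conditions: O3 (1.0 equiv), CH2Cl2, −78 °C; then Me2S, −78 °C to rt
Reagents that add atoms: ozone, [O-][O+]=O
Why: Ozonolysis with reductive work-up should cleave the electron-rich trisubstituted alkene much faster than the vinyl group, and the γ-hydroxy aldehyde closes to the lactol; the C4 carbinol centre comes unchanged from linalool.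

**Step 2**
Reactants: 2 (5S)-5-ethenyl-5-methyloxolan-2-ol
Product: 4 (6S)-6-ethenyl-6-methyloxan-2-ol, via enol ether 3 (not isolated)
Conditions: MeOCH2PPh3Cl, KOtBu, THF, 0 °C to rt; then 1 M aq. HCl, THF, rt
Reagents that add atoms: (methoxymethyl)triphenylphosphonium chloride, COC[P+](c1ccccc1)(c1ccccc1)c1ccccc1.[Cl-]; water, O
Why: Wittig methoxymethylenation of the lactol through its open-chain aldehyde, then mild hydrolysis of the enol ether, adds C10 and gives the homologous aldehyde, which closes to the six-membered lactol.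

**Step 3**
Reactants: 4 (6S)-6-ethenyl-6-methyloxan-2-ol
Product: 5 (3S)-3-methyloct-1-en-7-yn-3-ol
Conditions: MeC(O)C(N2)P(O)(OMe)2, K2CO3, MeOH, 0 °C to rt
Reagents that add atoms: dimethyl (1-diazo-2-oxopropyl)phosphonate, CC(=O)C(=[N+]=[N-])P(=O)(OC)OC
Why: Seyferth–Gilbert homologation with the Ohira–Bestmann reagent converts the masked aldehyde into the terminal alkyne C10≡C9 under mild base that leaves the tertiary allylic alcohol alone.

**Step 4**
Reactants: 6 (S)-3-methylpentanoic acid
Product: 7 (S)-3-methylpentanoyl chloride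
Conditions: (COCl)2, DMF (cat.), CH2Cl2, 0 °C to rt
Reagents that add atoms: oxalyl chloride, O=C(Cl)C(=O)Cl
Why: Standard acid chloride formation through the Vilsmeier-type intermediate; the stereocentre is β to the carbonyl and cannot epimerise.

**Step 5**
Reactants: 5 (3S)-3-methyloct-1-en-7-yn-3-ol; 7 (S)-3-methylpentanoyl chloride
Product: 9 (3S,6E,11S)-11-hydroxy-3,7,11-trimethyltrideca-6,12-dien-5-one, via alkenylalane 8 (not isolated)
Conditions: Me3Al (3 equiv), Cp2ZrCl2 (20 mol %), CH2Cl2, 0 °C to rt; volatiles removed; then ZnCl2, Pd(PPh3)4 (5 mol %), 7, THF, 0 °C to rt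
Reagents that add atoms: trimethylaluminium, C[Al](C)C
Why: Zirconium-catalysed syn methylalumination of the terminal alkyne (Negishi carboalumination) puts the methyl on C10 and aluminium on C9, and palladium-catalysed acylation with 7 proceeds with retention, so the acyl group ends cis to C14 in the (E)-enone; the hydroxyl is masked in situ as its aluminium alkoxide and the isolated vinyl group is not carbometalated.

**Step 6**
Reactants: 10 3-bromobut-3-en-1-ol
Product: 11 [(3-bromobut-3-en-1-yl)oxy]triethylsilane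
Conditions: Et3SiCl, imidazole, CH2Cl2, 0 °C
Reagents that add atoms: chlorotriethylsilane, CC[Si](Cl)(CC)CC
Why: Routine silylation of the primary alcohol; the triethylsilyl ether is chosen because it can later be oxidised directly to the aldehyde.

**Step 7**
Reactants: 9 (3S,6E,11S)-11-hydroxy-3,7,11-trimethyltrideca-6,12-dien-5-one; 11 [(3-bromobut-3-en-1-yl)oxy]triethylsilane
Product: 12 (3S,6E,11S,12E)-11-hydroxy-3,7,11-trimethyl-14-methylidene-16-(triethylsilyloxy)hexadeca-6,12-dien-5-one
Conditions: Pd(OAc)2 (5 mol %), n-Bu4NCl, NaHCO3, DMF, 60 °C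
Reagents that add atoms: none
Why: Heck reaction in which the alkenylpalladium bromide adds to the terminal carbon of the vinyl carbinol and, with no hydrogen on the carbinol carbon, β-hydride elimination can only give the (E)-1,3-diene; the β,β-disubstituted enone is inert.

**Step 8**
Reactants: 12 (3S,6E,11S,12E)-11-hydroxy-3,7,11-trimethyl-14-methylidene-16-(triethylsilyloxy)hexadeca-6,12-dien-5-one
Product: 13 9β-[(3S)-3-methylpentanoyl]-12-(triethylsilyloxy)-13-nor-5αH-eudesm-6-en-4β-ol
Conditions: toluene (0.01 M), BHT (cat.), 150 °C, sealed tube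
Reagents that add atoms: none
Why: Thermal intramolecular Diels–Alder reaction of an (E)-enone-activated 1,7,9-decatriene, a concerted but asynchronous [4+2] cycloaddition in which C5–C10 bonding runs ahead of C8–C9. Ring B is closed by the cycloaddition itself and ring A by the four-carbon tether C1–C4, which folds chair-like and fixes the regiochemistry. Suprafacial addition to the (E)-dienophile places the acyl group on C9 cis to C14 on C10, and the endo arrangement of the carbonyl under the diene, with the tether anti, should give the trans ring fusion (5α-H anti to C14). The absolute sense comes from the C4 carbinol: in the chair-like tether the small hydroxyl rather than the C15 methyl should take the axial site that is 1,3-diaxial to the incoming C14, so the dienophile adds to the diene face syn to oxygen and C5, C9 and C10 are set relative to (4S). The step therefore needs endo and π-facial selectivity, the first secured by the conjugated ketone and the second by the methyl/hydroxyl size difference at C4; the other cycloadducts are diastereomers of 13 and should be separable, so enantiopurity is not at stake. The 4β-hydroxyl formed here is a control element only, used again in step 9 and replaced in steps 11 and 12.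

**Step 9**
Reactants: 13 9β-[(3S)-3-methylpentanoyl]-12-(triethylsilyloxy)-13-nor-5αH-eudesm-6-en-4β-ol
Product: 14 9β-[(3S)-3-methylpentanoyl]-12-(triethylsilyloxy)-13-nor-5αH,7βH-eudesman-4β-ol
Conditions: H2 (1 atm), [Ir(cod)(PCy3)(py)]PF6 (5 mol %), CH2Cl2, rt
Reagents that add atoms: none
Why: Hydroxyl-directed hydrogenation with Crabtree's catalyst: iridium bound to the axial 4β-hydroxyl (assisted by the 9β-carbonyl) should deliver H2 to the β face of C6=C7 against the steric bias of C14, which sets 7β-H and the axial 7α side chain.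

**Step 10**
Reactants: 14 9β-[(3S)-3-methylpentanoyl]-12-(triethylsilyloxy)-13-nor-5αH,7βH-eudesman-4β-ol
Product: 15 4β-hydroxy-12-(triethylsilyloxy)-13-nor-5αH,7βH-eudesman-9β-yl (3S)-3-methylpentanoate
Conditions: mCPBA, NaHCO3, CH2Cl2, rt
Reagents that add atoms: 3-chloroperoxybenzoic acid, O=C(OO)c1cccc(Cl)c1
Why: Baeyer–Villiger oxidation in which the secondary ring carbon C9 migrates in preference to the primary CH2 of the acyl chain and with retention, turning the 9β-acyl group into the 9β-(3-methylpentanoyloxy) ester.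

**Step 11**
Reactants: 15 4β-hydroxy-12-(triethylsilyloxy)-13-nor-5αH,7βH-eudesman-9β-yl (3S)-3-methylpentanoate
Product: 16 12-(triethylsilyloxy)-13-nor-5αH,7βH-eudesm-4(15)-en-9β-yl (3S)-3-methylpentanoate
Conditions: Burgess reagent (MeO2CN−SO2N+Et3), benzene, 50 °C
Reagents that add atoms: none
Why: Burgess dehydration by syn elimination: the axial 4β-sulfamate has syn hydrogens only on C15 and C3 (5α-H is anti), so the exocyclic alkene is expected as the main product, and any 3-ene isomer would give the same C4 radical in step 12.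

**Step 12**
Reactants: 16 12-(triethylsilyloxy)-13-nor-5αH,7βH-eudesm-4(15)-en-9β-yl (3S)-3-methylpentanoate
Product: 18 4α-hydroxy-12-(triethylsilyloxy)-13-nor-5αH,7βH-eudesman-9β-yl (3S)-3-methylpentanoate, via hydroperoxide 17 (not isolated)
Conditions: Co(acac)2 (20 mol %), PhSiH3, O2 (1 atm), i-PrOH, rt; then PPh3
Reagents that add atoms: dioxygen, O=O
Why: Mukaiyama hydration (hydrogen-atom transfer to C15, then capture of the planar tertiary C4 radical by O2): oxygen should enter from the equatorial α face, away from the 1,3-diaxial C14 methyl, which sets 4α-OH and 4β-CH3; the phosphine reduces the hydroperoxide.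

**Step 13**
Reactants: 18 4α-hydroxy-12-(triethylsilyloxy)-13-nor-5αH,7βH-eudesman-9β-yl (3S)-3-methylpentanoate
Product: 19 4α-hydroxy-12-oxo-13-nor-5αH,7βH-eudesman-9β-yl (3S)-3-methylpentanoate
Conditions: (COCl)2, DMSO, CH2Cl2, −78 to −40 °C; then Et3N, −78 °C to rt
Reagents that add atoms: none
Why: Swern oxidation carried out directly on the primary triethylsilyl ether, which is cleaved in situ by the chlorosulfonium reagent and oxidised to the aldehyde; the tertiary alcohol and the ester are inert.

**Step 14**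
Reactants: 19 4α-hydroxy-12-oxo-13-nor-5αH,7βH-eudesman-9β-yl (3S)-3-methylpentanoate
Product: 20 4α-hydroxy-12-oxo-5αH,7βH-eudesm-11(13)-en-9β-yl (3S)-3-methylpentanoate
Conditions: aq. CH2O, pyrrolidine (10 mol %), EtCO2H (10 mol %), i-PrOH, 45 °C
Reagents that add atoms: formaldehyde, C=O
Why: Amine-catalysed Mannich condensation with formaldehyde and elimination (α-methylenation of an aldehyde) installs C13 under conditions that spare the ester; C7 is not enolisable and keeps its configuration.

**Step 15**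
Reactants: 20 4α-hydroxy-12-oxo-5αH,7βH-eudesm-11(13)-en-9β-yl (3S)-3-methylpentanoate
Product: 21 4α-hydroxy-9β-[(3S)-3-methylpentanoyloxy]-5αH,7βH-eudesm-11(13)-en-12-oic acid (CNP0471281.1)
Conditions: NaClO2, NaH2PO4, 2-methyl-2-butene, t-BuOH/H2O, rt
Reagents that add atoms: sodium chlorite, [Na+].[O-]Cl=O
Why: Pinnick oxidation converts the α-methylene aldehyde into the acrylic acid without touching the alkene, the tertiary alcohol or the C9 ester.

**Compound list**

1 | (S)-(+)-linalool, (3S)-3,7-dimethylocta-1,6-dien-3-ol | C=C[C@@](C)(O)CCC=C(C)C | starting material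
2 | (5S)-5-ethenyl-5-methyloxolan-2-ol | C=C[C@]1(C)CCC(O)O1 | intermediate
3 | (5S)-1-methoxy-5-methylhepta-1,6-dien-5-ol (enol ether, E/Z) | C=C[C@@](C)(O)CCC=COC | intermediate
4 | (6S)-6-ethenyl-6-methyloxan-2-ol | C=C[C@]1(C)CCCC(O)O1 | intermediate
5 | (3S)-3-methyloct-1-en-7-yn-3-ol | C=C[C@@](C)(O)CCCC#C | intermediate
6 | (S)-3-methylpentanoic acid | CC[C@H](C)CC(=O)O | starting material
7 | (S)-3-methylpentanoyl chloride | CC[C@H](C)CC(=O)Cl | intermediate
8 | (E)-alkenyl(dimethyl)alane from 5, hydroxyl as its dimethylaluminium alkoxide | C=C[C@@](C)(O[Al](C)C)CCC/C(C)=C/[Al](C)C | intermediate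
9 | (3S,6E,11S)-11-hydroxy-3,7,11-trimethyltrideca-6,12-dien-5-one | CC[C@H](C)CC(=O)/C=C(\C)CCC[C@](C)(O)C=C | intermediate
10 | 3-bromobut-3-en-1-ol | C=C(Br)CCO | starting material
11 | [(3-bromobut-3-en-1-yl)oxy]triethylsilane | C=C(Br)CCO[Si](CC)(CC)CC | intermediate
12 | (3S,6E,11S,12E)-11-hydroxy-3,7,11-trimethyl-14-methylidene-16-(triethylsilyloxy)hexadeca-6,12-dien-5-one | CC[C@H](C)CC(=O)/C=C(\C)CCC[C@](C)(O)/C=C/C(=C)CCO[Si](CC)(CC)CC | intermediate
13 | 9β-[(3S)-3-methylpentanoyl]-12-(triethylsilyloxy)-13-nor-5αH-eudesm-6-en-4β-ol (trans-fused; C15 α, C14 β) | CC[Si](CC)(CC)OCCC1=C[C@H]2[C@@](C)(O)CCC[C@]2(C)[C@@H](C(=O)C[C@@H](C)CC)C1 | intermediate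
14 | 9β-[(3S)-3-methylpentanoyl]-12-(triethylsilyloxy)-13-nor-5αH,7βH-eudesman-4β-ol | CC[Si](CC)(CC)OCC[C@H]1C[C@H](C(=O)C[C@@H](C)CC)[C@@]2(C)CCC[C@](C)(O)[C@@H]2C1 | intermediate
15 | 4β-hydroxy-12-(triethylsilyloxy)-13-nor-5αH,7βH-eudesman-9β-yl (3S)-3-methylpentanoate | CC[Si](CC)(CC)OCC[C@H]1C[C@H](OC(=O)C[C@@H](C)CC)[C@@]2(C)CCC[C@](C)(O)[C@@H]2C1 | intermediate
16 | 12-(triethylsilyloxy)-13-nor-5αH,7βH-eudesm-4(15)-en-9β-yl (3S)-3-methylpentanoate | CC[Si](CC)(CC)OCC[C@H]1C[C@H](OC(=O)C[C@@H](C)CC)[C@@]2(C)CCCC(=C)[C@@H]2C1 | intermediate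
17 | 4α-hydroperoxy-12-(triethylsilyloxy)-13-nor-5αH,7βH-eudesman-9β-yl (3S)-3-methylpentanoate | CC[Si](CC)(CC)OCC[C@H]1C[C@H](OC(=O)C[C@@H](C)CC)[C@@]2(C)CCC[C@@](C)(OO)[C@@H]2C1 | intermediate
18 | 4α-hydroxy-12-(triethylsilyloxy)-13-nor-5αH,7βH-eudesman-9β-yl (3S)-3-methylpentanoate | CC[Si](CC)(CC)OCC[C@H]1C[C@H](OC(=O)C[C@@H](C)CC)[C@@]2(C)CCC[C@@](C)(O)[C@@H]2C1 | intermediate
19 | 4α-hydroxy-12-oxo-13-nor-5αH,7βH-eudesman-9β-yl (3S)-3-methylpentanoate | O=CC[C@H]1C[C@H](OC(=O)C[C@@H](C)CC)[C@@]2(C)CCC[C@@](C)(O)[C@@H]2C1 | intermediate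
20 | 4α-hydroxy-12-oxo-5αH,7βH-eudesm-11(13)-en-9β-yl (3S)-3-methylpentanoate | C=C(C=O)[C@H]1C[C@H](OC(=O)C[C@@H](C)CC)[C@@]2(C)CCC[C@@](C)(O)[C@@H]2C1 | intermediate
21 | 4α-hydroxy-9β-[(3S)-3-methylpentanoyloxy]-5αH,7βH-eudesm-11(13)-en-12-oic acid (CNP0471281.1) | C=C(C(=O)O)[C@H]1C[C@H](OC(=O)C[C@@H](C)CC)[C@@]2(C)CCC[C@@](C)(O)[C@@H]2C1 | target

**Step count.** Total: 15 steps. Longest linear sequence: 13 steps (1, 2, 3, 5, 7 to 15).

**Steps most likely to fail**

Step 8. The C4 carbinol may discriminate the two diene faces only weakly, and endo selectivity may erode at the temperature needed, so that facially wrong or cis-fused cycloadducts form. The fallback moves control to a chiral auxiliary on the dienophile in a Lewis-acid-promoted cycloaddition; it sets out from 5 and returns at 13. Alkenylalane 8, made from 5 as in step 5, is trapped with ClCO2Me to give methyl (2E,7S)-7-hydroxy-3,7-dimethylnona-2,8-dienoate F1. LiOH gives (2E,7S)-7-hydroxy-3,7-dimethylnona-2,8-dienoic acid F2. Its mixed pivalic anhydride acylates lithiated (4S)-4-benzyl-1,3-oxazolidin-2-one to give the N-enoyl imide F3. Heck coupling with 11 as in step 7 gives the triene imide F4. Me2AlCl (one equivalent is consumed by the hydroxyl) in CH2Cl2 at −30 °C chelates the imide in its s-cis form; the benzyl group blocks the Cα-re face, and the diene should add endo to the Cα-si face, the sense that the C4 carbinol also favours, to give the cycloadduct imide F5. MeNHOMe·HCl/Me3Al gives the Weinreb amide F6, and (S)-2-methylbutylmagnesium bromide converts it into 13.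

Step 12. Capture of the planar C4 radical by O2 may be unselective, or the radical may be reduced to the 4-H compound. The fallback is a two-electron route from 16 back to 18. mCPBA (NaHCO3, CH2Cl2, 0 °C) should epoxidise the exocyclic alkene from the equatorial α face to give the 4α,15-epoxide F7. PhSeNa ((PhSe)2, NaBH4, EtOH) opens it at the primary C15 to give the 15-(phenylselanyl)-4α-ol F8. Bu3SnH/AIBN (toluene, 80 °C) removes selenium to give 18.

Step 5. In the one-pot acylation, acyl transfer to the aluminium alkoxide or methyl transfer to 7 may compete with alkenyl transfer. The fallback separates the two events; it sets out from 5 (with 7) and returns at 9. Alkenylalane 8 is quenched with I2 to give (3S,7E)-8-iodo-3,7-dimethylocta-1,7-dien-3-ol F9. Separately, 7 with MeNHOMe·HCl and pyridine gives (3S)-N-methoxy-N,3-dimethylpentanamide F10. Deprotonation of F9 with MeLi, iodine–lithium exchange with t-BuLi (Et2O, −78 °C) and addition of F10 give 9.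

**Further compounds**

F1 | step 8 | methyl (2E,7S)-7-hydroxy-3,7-dimethylnona-2,8-dienoate | C=C[C@@](C)(O)CCC/C(C)=C/C(=O)OC
F2 | step 8 | (2E,7S)-7-hydroxy-3,7-dimethylnona-2,8-dienoic acid | C=C[C@@](C)(O)CCC/C(C)=C/C(=O)O
F3 | step 8 | (4S)-4-benzyl-3-[(2E,7S)-7-hydroxy-3,7-dimethylnona-2,8-dienoyl]-1,3-oxazolidin-2-one | C=C[C@@](C)(O)CCC/C(C)=C/C(=O)N1[C@@H](Cc2ccccc2)COC1=O
F4 | step 8 | triene imide: the (2E,7S,8E)-7-hydroxy-3,7-dimethyl-10-methylidene-12-(triethylsilyloxy)dodeca-2,8-dienoyl derivative of (4S)-4-benzyl-1,3-oxazolidin-2-one | C=C(CCO[Si](CC)(CC)CC)/C=C/[C@@](C)(O)CCC/C(C)=C/C(=O)N1[C@@H](Cc2ccccc2)COC1=O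
F5 | step 8 | cycloadduct imide: 13 with the 3-methylpentanoyl group replaced by the [(4S)-4-benzyl-2-oxo-1,3-oxazolidin-3-yl]carbonyl group | CC[Si](CC)(CC)OCCC1=C[C@H]2[C@@](C)(O)CCC[C@]2(C)[C@@H](C(=O)N2[C@@H](Cc3ccccc3)COC2=O)C1
F6 | step 8 | Weinreb amide: 13 with the 3-methylpentanoyl group replaced by the N-methoxy-N-methylcarbamoyl group | CC[Si](CC)(CC)OCCC1=C[C@H]2[C@@](C)(O)CCC[C@]2(C)[C@@H](C(=O)N(C)OC)C1
F7 | step 12 | 4α,15-epoxy-12-(triethylsilyloxy)-13-nor-5αH,7βH-eudesman-9β-yl (3S)-3-methylpentanoate | CC[Si](CC)(CC)OCC[C@H]1C[C@H](OC(=O)C[C@@H](C)CC)[C@@]2(C)CCC[C@]3(CO3)[C@@H]2C1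
F8 | step 12 | 4α-hydroxy-15-(phenylselanyl)-12-(triethylsilyloxy)-13-nor-5αH,7βH-eudesman-9β-yl (3S)-3-methylpentanoate | CC[Si](CC)(CC)OCC[C@H]1C[C@H](OC(=O)C[C@@H](C)CC)[C@@]2(C)CCC[C@@](C[Se]c3ccccc3)(O)[C@@H]2C1
F9 | step 5 | (3S,7E)-8-iodo-3,7-dimethylocta-1,7-dien-3-ol | C=C[C@@](C)(O)CCC/C(C)=C/I
F10 | step 5 | (3S)-N-methoxy-N,3-dimethylpentanamide | CC[C@H](C)CC(=O)N(C)OC
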